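## The problem

1-O-Caffeoylquinic acid (17) is a single cyclohexane, so no rings have to be joined; the task is the fully substituted carbon C1 and its relation to the three carbinol carbons. C1 carries the carboxyl carbon C7 and the oxygen O1. O1 is the most hindered oxygen of the molecule (tertiary, 1,3-diaxial to O3), yet it alone is acylated, by an (E)-caffeoyl group, while O3, O4 and O5 stay free. The ring holds a cis pair O3/O4, a trans pair O4/O5, and O1 cis to O3 and O4 (C7 cis to O5). Only C3 and C5 (both R, trans to each other) carry independent absolute configuration: as long as C1 is a ketone or ketal and O3 and O5 bear the same group, the two ring halves are constitutionally alike and of like configuration, so C4 is not stereogenic, and C1 can be set later by the ring once O3 and O5 are differentiated. The fragile points are the caffeoyl ester (it migrates to free neighbouring hydroxyls and is cleaved in base), the catechol (oxidised as its phenolate), the acid (lactonisation onto O5) and every 3,5-dioxygenated cyclohexanone on the way (β-elimination). The feature that opens the key step is the substitution of C1: bonded to the ring methylenes C2 and C6, to an acyloxy oxygen and to a carboxyl carbon, it is the retron of a Passerini reaction of a C1 ketone, with O1 the former carbonyl oxygen, C7 the former isocyanide carbon and the caffeoyl group the acid partner.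

## Retrosynthesis

**17 ⇒ 16.** Only protecting groups are cut: the O3–Si bond and the four acetal C–O bonds of a butane-2,3-diacetal on O4/O5, giving acid 16. Acid is kept for the end because the free triol of 17 lets a caffeoyl group wander in base, whereas the tertiary ester tolerates aqueous acid. Compound 16 is no smaller, but every hydroxyl that could accept an acyl group is masked, so all base chemistry can be done before it. The forward step must remove both groups without lactonisation onto O5.

**16 ⇒ 15 ⇒ 13.** The C7–N bond of N-acylindole 15 is cut, together with the two aryl acetate bonds. Compound 15 is traced to anilide 13 by opening the indole N–C2 bond back to an ortho acetal side chain. A nitrile, primary amide or simple ester at C7 would need conditions that also destroy the caffeate; the acylindole is an acyl donor that hydrolyses under conditions a tertiary cinnamate survives. Accepting that the acetates fall in the same step saves a separate deprotection and turns the catechol into a phenolate that deactivates the cinnamate towards hydroxide. The forward reactions must discriminate C7 from the O1 ester and keep the silyl ether through the acid step.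

**13 ⇒ 8 + 10 + 11.** The C1–C7 bond and the caffeoyl C(=O)–O1 bond are cut in one Passerini disconnection to ketone 8, acid 10 and isocyanide 11. The neighbouring cut, O1–acyl alone, would require esterifying a tertiary hydroxyl that is syn-axial to O3; the neighbouring cut C1–C7 alone (cyanohydrin) leaves both that acylation and a nitrile hydrolysis. The precursor 8 has no quaternary centre and no C7, and it has one stereocentre fewer; the three ring stereocentres it keeps are the ones that must direct C1. The forward reaction must add the isocyanide to the equatorial face of C1 and must not provoke β-elimination.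

**8 ⇒ 7 ⇒ 6 ⇒ 5.** Protecting-group bonds are cut back to triol 5. The diacetal is chosen for O4/O5 because it selects the trans diol and locks the chair that places O3 axial, which is the control element of the key step; a silyl ether on O3 then makes that axial group large. C1 is carried as a dimethyl ketal and not as a cyclic ketal: it is inert in the alcohol–orthoester medium of diacetal formation, where a dioxolane would exchange, and it is released by acid too weak to touch the diacetal or to trigger elimination. Triol 5 has no protecting-group differentiation at all.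

**5 ⇒ 4 ⇒ 1 + 2.** The C3–O and C5–O bonds are cut to the symmetric ketone 1 and two molecules of nitrosoarene 2 (double α-aminoxylation under amino-acid enamine catalysis), with the C4 carbonyl of the bis(aminoxy) ketone 3 reduced to give 4 and the N–O bonds then cleaved. Both absolute stereocentres come from one catalytic operation, and the C4 carbinol needs no control because 3 has a twofold axis through C1 and C4 that makes its two carbonyl faces equivalent. The alternative of cutting a ring C–C bond would demand an acyclic precursor with the same stereocentres already in place. The forward reaction must run twice, on opposite α-carbons, with the same facial sense.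

**10 ⇒ 9.** The two aryl acetate bonds are cut to caffeic acid 9; the acetates make the acid partner soluble and oxidation-stable for the key step.

## Roads not taken

**Alternative 1:** The cut is C1–C6. In the forward sense zinc inserts into the C–Br bond of the acyclic bromomethyl ketone keto ester A2 and the enolate adds to the keto ester carbonyl, closing the ring and creating the C1 carbinol of A1.
- Merits: the ring carbons and the C3/C4 cis diol can come from a chiral-pool acetonide, no enantioselective catalysis is needed, and the six-membered aldol-type closure is favourable. In these respects it is at least as good as the chosen plan.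
- Weak points: A1 is a β-hydroxy ketone (C1–OH β to the C5 carbonyl) and can reopen or dehydrate. The facial sense at C1 rests on a remote acetonide, and the C5 ketone must still be reduced trans to O4. The tertiary hydroxyl must then be acylated with an activated form of 10, which is the least reliable bond formation of the whole problem left to the end. The ethyl ester must finally be cleaved beside the caffeate, and A2 itself needs a multistep synthesis.
- Comparison: the chosen plan never acylates a tertiary alcohol and reaches 13 with all four ring stereocentres and the ester in place.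

**Alternative 2:** The cuts are C1–C6 and C2–C3. Buta-1,3-diene A5 adds to the 2-acyloxyacrolein A4 under iminium activation by a chiral amine salt, giving the cyclohexene A3 with C1 as a quaternary acyloxy aldehyde.
- Merits: this is the most direct construction of the O1-acyl/C1/C7 motif. It is catalytic, enantioselective and convergent, the caffeoyl ester is installed without any acylation, and the aldehyde is one mild oxidation from the acid. For C1 alone it is better than the Passerini step.
- Weak points: A3 contains none of the three carbinol centres. Its alkene spans only two of the three oxygenated positions, so the third needs allylic functionalisation of an unactivated methylene. All three C–O bonds must be set relative to a remote quaternary centre whose two faces differ only as acyloxy versus formyl. The required cis-3,4/trans-4,5 pattern is not what a single dihydroxylation gives. A5 is a sluggish diene for this activation mode, and the base-sensitive caffeate would be carried through every oxidation.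
- Comparison: the chosen plan inverts the order. The three carbinols are set first from a symmetric ketone and are then used to direct C1.

**Alternative 3:** The cut is C3–C4. Samarium diiodide A8 (SmI2, a divalent samarium reductant) converts one aldehyde of the dialdehyde A7 into a ketyl that adds to the other, closing the ring as the cis diol A6.
- Merits: C1 is fixed early and unambiguously from a chiral-pool hydroxy-acid acetal by self-regenerating alkylation, and the cis relation of O3/O4 matches the usual outcome of such pinacol closures. Its certainty at C1 is better than the chosen plan, whose main risk is exactly the facial selectivity there.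
- Weak points: A7 is a long, doubly functionalised chain with an epimerisable α-silyloxy aldehyde, and its C5 centre needs an asymmetric step of its own. Two new centres must form correctly relative to two existing ones, and the reductant A8 is consumed in at least two equivalents. After closure the dioxolanone must be opened, the new diol protected and the tertiary hydroxyl acylated, so the hard esterification returns.
- Comparison: the chosen plan is roughly half as long and makes the ester in the same step as the C1–C7 bond.

Key step: step 7

Remark: ketone 1 and isocyanide 11 are both catalogue compounds and are taken as purchased.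

## Route

Step 1
Reactants: 1 4,4-dimethoxycyclohexan-1-one; 2 nitrosobenzene (two molecules are incorporated)
Product: 4 (2R,6R)-4,4-dimethoxy-2,6-bis[(phenylamino)oxy]cyclohexan-1-ol, via bis(aminoxy) ketone 3 (not isolated)
Conditions: L-proline (30 mol %), 2 (2.5 equiv, slow addition), DMF, 0 °C; then NaBH4, MeOH, 0 °C
Reagents that add atoms: nitrosobenzene (the second molecule of 2), O=Nc1ccccc1
Why: Proline enamine catalysis (α-aminoxylation, an O-selective nitroso aldol reaction): the enamine of 1 attacks the oxygen of 2 on the face set by the catalyst's carboxylic acid, and with excess 2 the reaction is known to repeat on the α′ side with a second molecule of 2, so both new centres are R and trans (C2-symmetric 3). NaBH4 reduces the labile ketone in the same flask; the two carbonyl faces of 3 are related by the twofold axis, so the carbinol carbon is not stereogenic and a single alcohol should result.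

Step 2
Reactants: 4 (2R,6R)-4,4-dimethoxy-2,6-bis[(phenylamino)oxy]cyclohexan-1-ol
Product: 5 (1R,3R)-5,5-dimethoxycyclohexane-1,2,3-triol
Conditions: H2 (1 atm), 10% Pd/C, MeOH, rt
Reagents that add atoms: none
Why: Hydrogenolysis of the weak N–O bonds over Pd/C frees both hydroxyls with retention at carbon; nothing else in 4 is reducible and the dimethyl ketal is inert in neutral MeOH.

Step 3
Reactants: 5 (1R,3R)-5,5-dimethoxycyclohexane-1,2,3-triol
Product: 6 (3R,4R,5R)-1,1-dimethoxy-4,5-O-[(2S,3S)-2,3-dimethoxybutane-2,3-diyl]cyclohexane-3,4,5-triol (quinic acid numbering)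
Conditions: butane-2,3-dione, HC(OMe)3, CSA (cat.), MeOH, reflux; Et3N quench
Reagents that add atoms: butane-2,3-dione, CC(=O)C(C)=O; trimethyl orthoformate, COC(OC)OC
Why: Butane-2,3-diacetal formation under thermodynamic control selects the trans-diequatorial O4/O5 pair over the cis O3/O4 pair, because only there can both acetal methoxy groups be axial (two anomeric effects) in a trans-fused chair; the diol fixes both acetal carbons as S. Triol 5 has exactly one trans and one cis pair, so one regioisomer is expected, and the C1 dimethyl ketal equilibrates only with its own solvent.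

Step 4
Reactants: 6 (3R,4R,5R)-1,1-dimethoxy-4,5-O-[(2S,3S)-2,3-dimethoxybutane-2,3-diyl]cyclohexane-3,4,5-triol
Product: 7 (3R,4S,5R)-3-O-(tert-butyldimethylsilyl)-1,1-dimethoxy-4,5-O-[(2S,3S)-2,3-dimethoxybutane-2,3-diyl]cyclohexane-3,4,5-triol
Conditions: TBSCl, imidazole, DMAP (cat.), DMF, 40 °C
Reagents that add atoms: tert-butyldimethylsilyl chloride, CC(C)(C)[Si](C)(C)Cl
Why: Silyl ether formation on the one remaining (axial, secondary) hydroxyl; the chloride with imidazole is used because silyl triflates could ionise the dimethyl ketal, and no stereocentre is touched.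

Step 5
Reactants: 7 (3R,4S,5R)-3-O-(tert-butyldimethylsilyl)-1,1-dimethoxy-4,5-O-[(2S,3S)-2,3-dimethoxybutane-2,3-diyl]cyclohexane-3,4,5-triol
Product: 8 (3R,4S,5R)-3-(tert-butyldimethylsilyloxy)-4,5-O-[(2S,3S)-2,3-dimethoxybutane-2,3-diyl]-4,5-dihydroxycyclohexan-1-one
Conditions: PPTS (cat.), acetone–H2O, rt
Reagents that add atoms: water, O
Why: Acyclic dimethyl ketals hydrolyse under far weaker acid than the anomerically stabilised cyclic diacetal or a secondary TBS ether, so buffered pyridinium acid at room temperature should unmask C1 selectively and without β-elimination of the C3 silyloxy group.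

Step 6
Reactants: 9 caffeic acid
Product: 10 (E)-3-(3,4-diacetoxyphenyl)prop-2-enoic acid (di-O-acetylcaffeic acid)
Conditions: Ac2O, pyridine, rt; aqueous work-up
Reagents that add atoms: acetic anhydride, CC(=O)OC(C)=O
Why: Standard O-acetylation of the catechol; any mixed anhydride at the carboxyl group is hydrolysed on work-up and the E-alkene is unaffected.

Step 7
Reactants: 8 (3R,4S,5R)-3-(tert-butyldimethylsilyloxy)-4,5-O-[(2S,3S)-2,3-dimethoxybutane-2,3-diyl]-4,5-dihydroxycyclohexan-1-one; 10 di-O-acetylcaffeic acid; 11 1-isocyano-2-(2,2-dimethoxyethyl)benzene
Product: 13 1-O-(3,4-di-O-acetylcaffeoyl)-3-O-(tert-butyldimethylsilyl)-4,5-O-[(2S,3S)-2,3-dimethoxybutane-2,3-diyl]quinic acid 2-(2,2-dimethoxyethyl)anilide, via O-acyl imidate 12 (not isolated)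
Conditions: CH2Cl2 (about 1 M in 8), 10 and 11 in slight excess, rt to 35 °C
Reagents that add atoms: none
Why: This is a Passerini three-component reaction, known for cyclohexanones with carboxylic acids and aryl isocyanides in concentrated aprotic solution and applied here to a more hindered, oxygenated ketone. Acid 10 hydrogen-bonds to the C1 carbonyl of 8, the isocyanide carbon of 11 adds to C1 (C1–C7 bond) and the resulting nitrilium ion is taken by the caffeate to give imidate 12. A Mumm 1,4-acyl shift from the imidate oxygen to the C1 oxygen then forms the caffeoyl C(=O)–O1 bond irreversibly and leaves anilide 13, so the tertiary ester is made without acylating a tertiary alcohol. No ring is closed. The one new stereocentre, C1, is controlled by the locked chair of 8: the trans-fused diacetal holds O4 and O5 equatorial, which forces the C3–OTBS bond axial, and an axial approach to C1 would pass syn-axial to it. The isocyanide should therefore enter equatorially, placing C7 equatorial and O1 axial, cis to O3 and O4 as in 17. The step needs this facial selectivity and freedom from β-elimination; the first is secured by the axial silyloxy group, the second by the neutral, base-free medium near room temperature. The two β-oxygen substituents also raise the electrophilicity of the carbonyl, which offsets the modest nucleophilicity of an aryl isocyanide.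

Step 8
Reactants: 13 1-O-(3,4-di-O-acetylcaffeoyl)-3-O-(tert-butyldimethylsilyl)-4,5-O-[(2S,3S)-2,3-dimethoxybutane-2,3-diyl]quinic acid 2-(2,2-dimethoxyethyl)anilide
Product: 15 1-[1-O-(3,4-di-O-acetylcaffeoyl)-3-O-(tert-butyldimethylsilyl)-4,5-O-[(2S,3S)-2,3-dimethoxybutane-2,3-diyl]quinoyl]-1H-indole, via 2-methoxyindoline 14 (not isolated)
Conditions: CSA (10 mol %), quinoline (10 mol %), toluene, 80 °C
Reagents that add atoms: none
Why: Convertible-isocyanide unmasking: acid ionises the dimethyl acetal, the anilide nitrogen closes the five-membered ring to 14, and loss of methanol aromatises to the N-acylindole 15, an activated amide. The quinoline-buffered sulfonic acid in dry toluene should be too weak to cleave the secondary TBS ether, the diacetal or the tertiary ester, and C1 has no α-hydrogen to lose.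

Step 9
Reactants: 15 1-[1-O-(3,4-di-O-acetylcaffeoyl)-3-O-(tert-butyldimethylsilyl)-4,5-O-[(2S,3S)-2,3-dimethoxybutane-2,3-diyl]quinoyl]-1H-indole
Product: 16 1-O-caffeoyl-3-O-(tert-butyldimethylsilyl)-4,5-O-[(2S,3S)-2,3-dimethoxybutane-2,3-diyl]quinic acid
Conditions: LiOH·H2O, THF–H2O (degassed, argon), 0 °C to rt; then cold 1 M HCl to pH 3
Reagents that add atoms: lithium hydroxide, [Li+].[OH-]
Why: The N-acylindole is a weakly conjugated amide, so hydroxide adds to C7 and expels indolide under conditions that are mild for an ester; the aryl acetates fall in the same operation, and the phenolate they leave donates into the cinnamate, which together with its tertiary alkoxy group shields the O1 ester from saponification. O3, O4 and O5 are blocked, so the caffeoyl group cannot migrate, and the quaternary C1 cannot epimerise.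

Step 10
Reactants: 16 1-O-caffeoyl-3-O-(tert-butyldimethylsilyl)-4,5-O-[(2S,3S)-2,3-dimethoxybutane-2,3-diyl]quinic acid
Product: 17 1-O-caffeoylquinic acid
Conditions: CF3CO2H–H2O (9:1), 0 °C to rt; evaporation below 30 °C, reversed-phase purification
Reagents that add atoms: none
Why: Aqueous CF3CO2H hydrolyses the bis-ketal of the diacetal and the silyl ether in one operation, while the tertiary caffeate, the E-alkene and all four stereocentres are stable to acid; cold evaporation limits lactonisation onto O5.

## Compound list

1 | 4,4-dimethoxycyclohexan-1-one | COC1(OC)CCC(=O)CC1 | starting material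
2 | nitrosobenzene | O=Nc1ccccc1 | starting material
3 | (2R,6R)-4,4-dimethoxy-2,6-bis[(phenylamino)oxy]cyclohexan-1-one (trans, C2-symmetric; formed in the flask) | COC1(OC)C[C@@H](ONc2ccccc2)C(=O)[C@H](ONc2ccccc2)C1 | intermediate
4 | (2R,6R)-4,4-dimethoxy-2,6-bis[(phenylamino)oxy]cyclohexan-1-ol (carbinol carbon not stereogenic) | COC1(OC)C[C@@H](ONc2ccccc2)C(O)[C@H](ONc2ccccc2)C1 | intermediate
5 | (1R,3R)-5,5-dimethoxycyclohexane-1,2,3-triol (C2 not stereogenic) | COC1(OC)C[C@@H](O)C(O)[C@H](O)C1 | intermediate
6 | (3R,4R,5R)-1,1-dimethoxy-4,5-O-[(2S,3S)-2,3-dimethoxybutane-2,3-diyl]cyclohexane-3,4,5-triol (free 3-OH axial and cis to O4; O4/O5 trans-diequatorial; both acetal OMe axial) | COC1(OC)C[C@H]2O[C@@](OC)(C)[C@](OC)(C)O[C@@H]2[C@H](O)C1 | intermediate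
7 | 3-O-TBS ether of 6, (3R,4S,5R) | COC1(OC)C[C@H]2O[C@@](OC)(C)[C@](OC)(C)O[C@@H]2[C@H](O[Si](C)(C)C(C)(C)C)C1 | intermediate
8 | (3R,4S,5R)-3-(tert-butyldimethylsilyloxy)-4,5-O-[(2S,3S)-2,3-dimethoxybutane-2,3-diyl]-4,5-dihydroxycyclohexan-1-one | O=C1C[C@H]2O[C@@](OC)(C)[C@](OC)(C)O[C@@H]2[C@H](O[Si](C)(C)C(C)(C)C)C1 | intermediate
9 | caffeic acid, (E)-3-(3,4-dihydroxyphenyl)prop-2-enoic acid | O=C(O)/C=C/c1ccc(O)c(O)c1 | starting material
10 | di-O-acetylcaffeic acid, (E)-3-(3,4-diacetoxyphenyl)prop-2-enoic acid | CC(=O)Oc1ccc(/C=C/C(=O)O)cc1OC(C)=O | intermediate
11 | 1-isocyano-2-(2,2-dimethoxyethyl)benzene | [C-]#[N+]c1ccccc1CC(OC)OC | starting material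
12 | O-(di-O-acetylcaffeoyl) imidate of the 1-hydroxy anilide (Mumm precursor; C1 as in 13; formed in the flask) | CC(=O)Oc1ccc(/C=C/C(=O)OC(=Nc3ccccc3CC(OC)OC)[C@@]2(O)C[C@H]3O[C@@](OC)(C)[C@](OC)(C)O[C@@H]3[C@H](O[Si](C)(C)C(C)(C)C)C2)cc1OC(C)=O | intermediate
13 | 1-O-(3,4-di-O-acetylcaffeoyl)-3-O-TBS-4,5-O-[(2S,3S)-2,3-dimethoxybutane-2,3-diyl]quinic acid 2-(2,2-dimethoxyethyl)anilide (quinic acid configuration: O1 cis to O3 and O4, C7 cis to O5) | CC(=O)Oc1ccc(/C=C/C(=O)O[C@]2(C(=O)Nc3ccccc3CC(OC)OC)C[C@H]3O[C@@](OC)(C)[C@](OC)(C)O[C@@H]3[C@H](O[Si](C)(C)C(C)(C)C)C2)cc1OC(C)=O | intermediate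
14 | N-acyl-2-methoxyindoline from 13 (either epimer at the indoline carbon; formed in the flask) | CC(=O)Oc1ccc(/C=C/C(=O)O[C@]2(C(=O)N3C(OC)Cc4ccccc43)C[C@H]3O[C@@](OC)(C)[C@](OC)(C)O[C@@H]3[C@H](O[Si](C)(C)C(C)(C)C)C2)cc1OC(C)=O | intermediate
15 | N-acylindole: 1-[1-O-(3,4-di-O-acetylcaffeoyl)-3-O-TBS-4,5-O-(2,3-dimethoxybutane-2,3-diyl)quinoyl]-1H-indole | CC(=O)Oc1ccc(/C=C/C(=O)O[C@]2(C(=O)n3ccc4ccccc43)C[C@H]3O[C@@](OC)(C)[C@](OC)(C)O[C@@H]3[C@H](O[Si](C)(C)C(C)(C)C)C2)cc1OC(C)=O | intermediate
16 | 1-O-caffeoyl-3-O-TBS-4,5-O-[(2S,3S)-2,3-dimethoxybutane-2,3-diyl]quinic acid | O=C(/C=C/c1ccc(O)c(O)c1)O[C@]2(C(=O)O)C[C@H]3O[C@@](OC)(C)[C@](OC)(C)O[C@@H]3[C@H](O[Si](C)(C)C(C)(C)C)C2 | intermediate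
17 | 1-O-caffeoylquinic acid (3R,5R; O3/O4 cis, O4/O5 trans, O1 cis to O3 and O4) | O=C(/C=C/c1ccc(O)c(O)c1)O[C@]1(C(=O)O)C[C@@H](O)[C@H](O)[C@H](O)C1 | target

## Step count and risks

Total: 10 steps. Longest linear sequence: 9 steps (steps 1–5 and 7–10, from 1 to 17); step 6 is a one-step side branch.

**Step 7 (key step).** Most likely failure: slow, incomplete union. Ketone Passerini reactions are slower than aldehyde ones and the aryl isocyanide 11 is a weaker nucleophile than alkyl isocyanides. Long reaction times give room for β-elimination of the axial silyloxy group and for leakage to axial attack at C1. A larger silyl group on O3 is the tuning element for the facial question inside the step itself.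
Fallback, from 8 back to 13: the three-component union is split into two known operations.
- Ketone 8 and isocyanide 11 are combined with CF3CO2H and pyridine in CH2Cl2 at 0 °C (acid-promoted α-addition of an isocyanide to a carbonyl group). This gives the labile 1-O-trifluoroacetyl anilide F1.
- Bicarbonate work-up hydrolyses it to the α-hydroxy anilide F2 (3-O-TBS-4,5-O-diacetal quinic acid 2-(2,2-dimethoxyethyl)anilide).
- F2 is esterified on O1 with di-O-acetylcaffeoyl chloride F3 (from 10 with (COCl)2 and cat. DMF) in pyridine with DMAP, which rejoins the route at 13.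

**Step 9.** Most likely failure: the hindered acyl group on the quaternary C1 hydrolyses slowly, and on forcing the conditions hydroxide starts to cleave the caffeoyl ester or the catecholate oxidises.
Fallback, from 15 back to 16: hydrolysis is replaced by alcoholysis followed by a neutral unmasking.
- Compound 15 is treated with allyl alcohol and K2CO3 in THF at 0 °C. No hydroxide is present, so nothing is saponified, and the N-acylindole is a far better acyl donor towards the alkoxide than the hindered, phenolate-deactivated tertiary cinnamate. The product is the allyl ester F4 (allyl 1-O-caffeoyl-3-O-TBS-4,5-O-diacetal quinate, acetates transferred to the alcohol).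
- The allyl group is removed with Pd(PPh3)4 (zerovalent palladium, cat.) and morpholine in THF at rt, giving 16.

**Step 8.** Most likely failure: loss of the silyl ether, or methanol-induced acetyl exchange, under the acid and heat needed to drive the hindered anilide into the indole.
Fallback, from 13 back to 16, without any acid: the anilide is activated as its N-tert-butoxycarbonyl derivative F5 with Boc2O and DMAP in MeCN (the known activation of secondary amides towards hydrolysis). LiOH in THF–H2O then cleaves the acyl carbamate and the acetates to give 16 directly.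

**Step 1.** Most likely failure: the second aminoxylation stalls at the mono-adduct, or the bis(aminoxy) ketone decomposes before reduction (α-aminoxy ketones fragment readily).
Fallback, from 1 back to 4: the two C–O bonds are made in two separate single aminoxylations with isolation in between.
- Compound 1 in excess with slow addition of 2 (L-proline, DMF, 0 °C), the best-established form of the reaction, gives the mono-adduct F6, (R)-4,4-dimethoxy-2-[(phenylamino)oxy]cyclohexan-1-one.
- F6 is freed from 1 and resubjected with fresh L-proline and one equivalent of 2, so that catalyst control and the trans preference act together.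
- NaBH4 then gives 4.

**Step 10.** Most likely failure: slow removal of the hindered axial silyl ether while the product sits in strong acid, so that lactonisation onto O5 or acyl migration to the freed hydroxyls sets in.
Fallback, from 16 back to 17 in two stages: HF·pyridine buffered with pyridine in THF removes the silyl group first, giving F7 (1-O-caffeoyl-4,5-O-diacetal quinic acid). A short treatment with CF3CO2H–H2O then has only the diacetal to remove.

## Further compounds

F1 | step 7 | 1-O-trifluoroacetyl-3-O-TBS-4,5-O-[(2S,3S)-2,3-dimethoxybutane-2,3-diyl]quinic acid 2-(2,2-dimethoxyethyl)anilide | FC(F)(F)C(=O)O[C@]1(C(=O)Nc2ccccc2CC(OC)OC)C[C@H]2O[C@@](OC)(C)[C@](OC)(C)O[C@@H]2[C@H](O[Si](C)(C)C(C)(C)C)C1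
F2 | step 7 | 3-O-TBS-4,5-O-[(2S,3S)-2,3-dimethoxybutane-2,3-diyl]quinic acid 2-(2,2-dimethoxyethyl)anilide | O[C@]1(C(=O)Nc2ccccc2CC(OC)OC)C[C@H]2O[C@@](OC)(C)[C@](OC)(C)O[C@@H]2[C@H](O[Si](C)(C)C(C)(C)C)C1
F3 | step 7 | (E)-3-(3,4-diacetoxyphenyl)prop-2-enoyl chloride | CC(=O)Oc1ccc(/C=C/C(Cl)=O)cc1OC(C)=O
F4 | step 9 | allyl 1-O-caffeoyl-3-O-TBS-4,5-O-[(2S,3S)-2,3-dimethoxybutane-2,3-diyl]quinate | O=C(/C=C/c1ccc(O)c(O)c1)O[C@]2(C(=O)OCC=C)C[C@H]3O[C@@](OC)(C)[C@](OC)(C)O[C@@H]3[C@H](O[Si](C)(C)C(C)(C)C)C2
F5 | step 8 | N-tert-butoxycarbonyl derivative of anilide 13 | CC(=O)Oc1ccc(/C=C/C(=O)O[C@]2(C(=O)N(C(=O)OC(C)(C)C)c3ccccc3CC(OC)OC)C[C@H]3O[C@@](OC)(C)[C@](OC)(C)O[C@@H]3[C@H](O[Si](C)(C)C(C)(C)C)C2)cc1OC(C)=O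
F6 | step 1 | (R)-4,4-dimethoxy-2-[(phenylamino)oxy]cyclohexan-1-one | COC1(OC)CCC(=O)[C@H](ONc2ccccc2)C1
F7 | step 10 | 1-O-caffeoyl-4,5-O-[(2S,3S)-2,3-dimethoxybutane-2,3-diyl]quinic acid | O=C(/C=C/c1ccc(O)c(O)c1)O[C@]2(C(=O)O)C[C@H]3O[C@@](OC)(C)[C@](OC)(C)O[C@@H]3[C@H](O)C2
A1 | alternative 1 | ethyl 5-dehydro-3,4-O-isopropylidenequinate | CCOC(=O)[C@@]1(O)CC(=O)[C@@H]2OC(C)(C)O[C@@H]2C1
A2 | alternative 1 | ethyl (4R,5R)-7-bromo-4,5-(isopropylidenedioxy)-2,6-dioxoheptanoate | BrCC(=O)[C@@H]1OC(C)(C)O[C@@H]1CC(=O)C(=O)OCC
A3 | alternative 2 | (S)-1-formylcyclohex-3-en-1-yl (E)-3-(3,4-diacetoxyphenyl)acrylate | CC(=O)Oc1ccc(/C=C/C(=O)O[C@]2(C=O)CC=CCC2)cc1OC(C)=O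
A4 | alternative 2 | 1-formylvinyl (E)-3-(3,4-diacetoxyphenyl)acrylate [2-(di-O-acetylcaffeoyloxy)acrolein] | CC(=O)Oc1ccc(/C=C/C(=O)OC(=C)C=O)cc1OC(C)=O
A5 | alternative 2 | buta-1,3-diene | C=CC=C
A6 | alternative 3 | 5-O-TBS-quinic acid O1,C7-pivalaldehyde acetal (spiro 2-tert-butyl-1,3-dioxolan-4-one at C1) | CC(C)(C)[C@H]1O[C@@]2(C[C@@H](O[Si](C)(C)C(C)(C)C)[C@H](O)[C@H](O)C2)C(=O)O1
A7 | alternative 3 | 2-tert-butyl-5-(2-oxoethyl)-5-[2-(tert-butyldimethylsilyloxy)-3-oxopropyl]-1,3-dioxolan-4-one (configuration as in A6) | CC(C)(C)[C@H]1O[C@](C[C@@H](O[Si](C)(C)C(C)(C)C)C=O)(CC=O)C(=O)O1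
A8 | alternative 3 | samarium diiodide | I[Sm]I
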